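**Retrosynthetic overview**
1. Feature: chromone C2 carries only H. The carbon next to the α-stereocentre is a benzhydryl CH with two identical 4-hydroxyphenyl rings. Read backwards, one of these rings sat on C2 of a flavanone and the other on Cβ of a neighbouring chalcone, so the skeleton is a rearranged α,α'-linked bichalcone.
2. Last disconnection: the benzyl ether on the salicyl hydroxyl of the methoxy-bearing ring (ring A'), removed by hydrogenolysis.
3. Key disconnection: the O1–C2 bond of the pyranone (ring C) and the benzhydryl C–aryl bond. One chiral-acid cascade on the E,E-bichalcone makes both: oxa-Michael closure, 1,4-aryl shift through a spirodienone, chromone formation, enantioselective enol protonation.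
4. Bichalcone: the Cα–Cα' bond comes from a Stille coupling of a (Z)-α-bromochalcone (ring A half) with a (Z)-α-stannyl allylic alcohol (ring A' half). Oxidation and buffered fluoride desilylation follow.
5. Ring order: all five benzene rings are bought. Ring C is the only ring built and it closes in the key step; the five-membered spiro ring is transient.

Key step: step 12

Assumption: the facial sense of the chiral acid cannot be derived from precedent, so the enantiomer of the acid that leads to the R ketone is assigned by screening.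
Abbreviations: TBS = tert-butyldimethylsilyl, Bn = benzyl.

**Step 1**
Reactants: 1 2,4-dihydroxyacetophenone; 2 4-hydroxybenzaldehyde
Product: 3 isoliquiritigenin (E)-1-(2,4-dihydroxyphenyl)-3-(4-hydroxyphenyl)prop-2-en-1-one
Conditions: KOH (60% aq), EtOH, 0 °C to rt; then 2 M HCl to pH 5
Reagents that add atoms: none
Why: Claisen–Schmidt condensation, in which the acetophenone enolate adds to the aldehyde and E1cB loss of water gives the E-enone; the unprotected version is the standard preparation of this chalcone.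

**Step 2**
Reactants: 3 isoliquiritigenin
Product: 4 (E)-1-[2,4-bis(TBS-oxy)phenyl]-3-[4-(TBS-oxy)phenyl]prop-2-en-1-one
Conditions: TBSCl (4 equiv), imidazole (8 equiv), 4-(dimethylamino)pyridine (0.1 equiv), DMF, 40 °C
Reagents that add atoms: tert-butyldimethylsilyl chloride, CC(C)(C)[Si](C)(C)Cl
Why: Silyl ether formation caps all three phenols (the chelated ortho one last) with a group that buffered fluoride removes later, so no acid able to start the cascade is needed before step 12.

**Step 3**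
Reactants: 4 tris-TBS chalcone
Product: 6 (Z)-2-bromo-1-[2,4-bis(TBS-oxy)phenyl]-3-[4-(TBS-oxy)phenyl]prop-2-en-1-one, via chalcone dibromide 5 (not isolated)
Conditions: Br2 (1.0 equiv), CH2Cl2, −78 °C to 0 °C; then Et3N (3 equiv), 0 °C to rt
Reagents that add atoms: bromine, BrBr
Why: Bromine addition to the electron-rich styrenyl C=C and E1cB dehydrobromination (the classical α-bromochalcone synthesis) should give the more stable Z isomer, with the aryl group trans to the aroyl group; one equivalent at low temperature limits ring bromination.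

**Step 4**
Reactants: 2 4-hydroxybenzaldehyde
Product: 7 4-(TBS-oxy)benzaldehyde
Conditions: TBSCl, imidazole, CH2Cl2, rt
Reagents that add atoms: tert-butyldimethylsilyl chloride, CC(C)(C)[Si](C)(C)Cl
Why: Silyl ether formation gives a phenol protection that tolerates organolithium, tin hydride and palladium chemistry.

**Step 5**
Reactants: 7 4-(TBS-oxy)benzaldehyde
Product: 8 tert-butyl[4-(2,2-dibromovinyl)phenoxy]dimethylsilane
Conditions: CBr4 (2 equiv), PPh3 (4 equiv), CH2Cl2, 0 °C
Reagents that add atoms: carbon tetrabromide, BrC(Br)(Br)Br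
Why: Ramirez olefination (first stage of the Corey–Fuchs sequence) converts the aldehyde into the 1,1-dibromoalkene under neutral conditions that spare the aryl silyl ether.

**Step 6**
Reactants: 9 2-hydroxy-4-methoxybenzaldehyde
Product: 10 2-(benzyloxy)-4-methoxybenzaldehyde
Conditions: BnBr, K2CO3, DMF, 50 °C
Reagents that add atoms: benzyl bromide, BrCc1ccccc1
Why: Williamson ether synthesis installs the one group that later prevents ring A' from forming a flavanone.

**Step 7**
Reactants: 8 dibromoalkene; 10 2-(benzyloxy)-4-methoxybenzaldehyde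
Product: 12 racemic 1-[2-(benzyloxy)-4-methoxyphenyl]-3-[4-(TBS-oxy)phenyl]prop-2-yn-1-ol, via lithium acetylide 11 (not isolated)
Conditions: n-BuLi (2.1 equiv), THF, −78 °C to 0 °C; then 10, −78 °C; then H2O
Reagents that add atoms: none
Why: In the second stage of the Corey–Fuchs sequence (Br/Li exchange, loss of LiBr, deprotonation) the acetylide forms and adds 1,2 to the aldehyde; the carbinol centre is racemic and is removed in step 10.

**Step 8**
Reactants: 12 propargylic alcohol
Product: 13 racemic (Z)-1-[2-(benzyloxy)-4-methoxyphenyl]-3-[4-(TBS-oxy)phenyl]-2-(tributylstannyl)prop-2-en-1-ol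
Conditions: [Cp*RuCl]4 (Cp* = C5Me5, 2.5 mol%), Bu3SnH (1.1 equiv, slow addition), CH2Cl2, rt
Reagents that add atoms: tributyltin hydride, CCCC[SnH](CCCC)CCCC
Why: In this hydroxyl-directed ruthenium-catalysed trans-hydrostannation of a propargylic alcohol, the OH···Cl–Ru hydrogen bond steers tin to the alkyne carbon next to the carbinol, and trans addition places tin cis to the aryl group (Z).

**Step 9**
Reactants: 6 (Z)-α-bromochalcone; 13 (Z)-alkenylstannane
Product: 14 (2E,3E)-4-[2-(benzyloxy)-4-methoxyphenyl]-1-[2,4-bis(TBS-oxy)phenyl]-4-hydroxy-2,3-bis[4-(TBS-oxy)benzylidene]butan-1-one (racemic carbinol)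
Conditions: Pd(PPh3)4 (10 mol%), Cu(O2CC4H3S) (copper thiophene-2-carboxylate, 1.5 equiv), [NBu4][Ph2PO2] (1.5 equiv), DMF, rt, dark
Reagents that add atoms: none
Why: Stille–Migita coupling, helped by tin-to-copper exchange and by the phosphinate as tin scavenger, joins Cα and Cα' with retention at both alkenyl carbons and should give the E,E-diene; it is preferred to a double aldol condensation on the 1,4-diketone, which can drain into furans and 2-benzyl-2-ene-1,4-diones.

**Step 10**
Reactants: 14 dienyl alcohol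
Product: 15 (2E,3E)-1-[2-(benzyloxy)-4-methoxyphenyl]-4-[2,4-bis(TBS-oxy)phenyl]-2,3-bis[4-(TBS-oxy)benzylidene]butane-1,4-dione
Conditions: Dess–Martin periodinane (1.5 equiv), NaHCO3, CH2Cl2, 0 °C to rt, dark
Reagents that add atoms: none
Why: Dess–Martin oxidation of the benzylic and allylic secondary alcohol removes the racemic carbinol centre and gives a diketone with no enolisable hydrogen.

**Step 11**
Reactants: 15 silylated bichalcone
Product: 16 (2E,3E)-1-[2-(benzyloxy)-4-methoxyphenyl]-4-(2,4-dihydroxyphenyl)-2,3-bis(4-hydroxybenzylidene)butane-1,4-dione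
Conditions: Bu4NF (4.4 equiv), AcOH (4.4 equiv), THF, 0 °C, dark; pH 7 buffer work-up, used at once
Reagents that add atoms: none
Why: Fluoride cleaves the four aryl silyl ethers while acetic acid keeps out both free phenoxide (base-induced closure) and strong acid (racemic cascade); the benzyl ether and enones are untouched, and any flavanone formed early lies on the path of step 12.

**Step 12**
Reactants: 16 bichalcone
Product: 20 (2R)-3-{1-[2-(benzyloxy)-4-methoxyphenyl]-3,3-bis(4-hydroxyphenyl)-1-oxopropan-2-yl}-7-hydroxy-4H-chromen-4-one, via flavanone 17 (not isolated), via spirodienone enol 18 (not isolated), via chromone enol 19 (not isolated)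
Conditions: 3,3'-bis(2,4,6-triisopropylphenyl)-1,1'-binaphthyl-2,2'-diyl N-triflylphosphoramide (10 mol%) of the enantiomeric series that gives (2R)-20, CH2Cl2/MTBE 4:1 (0.02 M), 4 Å molecular sieves, −20 °C to 0 °C, dark
Reagents that add atoms: none
Why: Proposed new method: the chiral acid shuttles protons between the para-hydroxyls and the carbonyl oxygens, so the one free ortho-hydroxyl of ring A adds to the β-carbon of its own enone (O1–C2 bond, 6-endo-trig oxa-Michael closure of ring C) to give flavanone 17, whose C2 aryl sits four atoms from the β-carbon of the second arm. That arm reacts as its p-quinone methide enol tautomer, and the ipso carbon of the C2 aryl, activated by its own para-hydroxyl, attacks its β-carbon (new C–aryl bond; transient five-membered ring, 5-exo-trig when counted on the exocyclic quinone methide C=C) to give the neutral spirodienone 18. Push–pull fragmentation of the C2–spiro bond (the O1 lone pair pushes, the protonated dienone oxygen pulls) rearomatises the migrating ring on the benzhydryl carbon and leaves an oxocarbenium ion that loses H3 to the counter-anion, so the aromatic 4-pyranone of 19 makes the sequence irreversible. The enol of 19 is then protonated at the α-carbon inside its hydrogen-bonded pair with the acid; C2, C3 and the spiro carbon have been erased by then, so the 3,3'-aryl pocket of the catalyst is the only element that chooses the face and sets R. The closest known reaction types are acid-catalysed cyclisation of 2'-hydroxychalcones to flavanones, Ar1-5 participation and 1,4-aryl shifts through spiro[4.5]dienones or cyclohexadienyl cations, additions to p-quinone methides formed in situ under BINOL-derived phosphoric acids, and Nazarov cyclisation followed by enantioselective enol protonation under N-triflylphosphoramides, the member of the BINOL phosphoric acid family chosen here because a plain phosphoric diester may be too weak to drive the fragmentation. Three selectivities are needed: direction of the shift (the benzyl ether leaves only ring A able to form a flavanone), ipso instead of ortho attack (the para-hydroxyl activates only the ipso carbon, whereas the ortho carbons that would lead to a 1-aryl-1,2-dihydronaphthalene are meta to it) and intramolecular over intermolecular capture of the quinone methide (high dilution).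

**Step 13**
Reactants: 20 benzyl ether of the target
Product: 21 (2R)-7-hydroxy-3-[1-(2-hydroxy-4-methoxyphenyl)-3,3-bis(4-hydroxyphenyl)-1-oxopropan-2-yl]-4H-chromen-4-one (target)
Conditions: H2 (1 atm), 10% Pd/C, EtOAc, rt, stopped after one equivalent of H2
Reagents that add atoms: none
Why: Catalytic hydrogenolysis of the aryl benzyl ether runs under neutral conditions, the 3-substituted chromone C2–C3 bond and the aryl ketones reduce much more slowly, and without acid or base the α-stereocentre cannot enolise.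

**Compound list**
1 | 2,4-dihydroxyacetophenone | CC(=O)c1ccc(O)cc1O | starting material
2 | 4-hydroxybenzaldehyde | O=Cc1ccc(O)cc1 | starting material
3 | isoliquiritigenin, (E)-1-(2,4-dihydroxyphenyl)-3-(4-hydroxyphenyl)prop-2-en-1-one | O=C(/C=C/c1ccc(O)cc1)c1ccc(O)cc1O | intermediate
4 | (E)-1-[2,4-bis(TBS-oxy)phenyl]-3-[4-(TBS-oxy)phenyl]prop-2-en-1-one | CC(C)(C)[Si](C)(C)Oc1ccc(/C=C/C(=O)c2ccc(O[Si](C)(C)C(C)(C)C)cc2O[Si](C)(C)C(C)(C)C)cc1 | intermediate
5 | 2,3-dibromo-1-[2,4-bis(TBS-oxy)phenyl]-3-[4-(TBS-oxy)phenyl]propan-1-one (racemic anti adduct, both centres lost in the same step) | CC(C)(C)[Si](C)(C)Oc1ccc(C(Br)C(Br)C(=O)c2ccc(O[Si](C)(C)C(C)(C)C)cc2O[Si](C)(C)C(C)(C)C)cc1 | intermediate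
6 | (Z)-2-bromo-1-[2,4-bis(TBS-oxy)phenyl]-3-[4-(TBS-oxy)phenyl]prop-2-en-1-one | CC(C)(C)[Si](C)(C)Oc1ccc(/C=C(\Br)C(=O)c2ccc(O[Si](C)(C)C(C)(C)C)cc2O[Si](C)(C)C(C)(C)C)cc1 | intermediate
7 | 4-(TBS-oxy)benzaldehyde | CC(C)(C)[Si](C)(C)Oc1ccc(C=O)cc1 | intermediate
8 | tert-butyl[4-(2,2-dibromovinyl)phenoxy]dimethylsilane | CC(C)(C)[Si](C)(C)Oc1ccc(C=C(Br)Br)cc1 | intermediate
9 | 2-hydroxy-4-methoxybenzaldehyde | COc1ccc(C=O)c(O)c1 | starting material
10 | 2-(benzyloxy)-4-methoxybenzaldehyde | COc1ccc(C=O)c(OCc2ccccc2)c1 | intermediate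
11 | lithium [4-(TBS-oxy)phenyl]acetylide | [Li]C#Cc1ccc(O[Si](C)(C)C(C)(C)C)cc1 | intermediate
12 | 1-[2-(benzyloxy)-4-methoxyphenyl]-3-[4-(TBS-oxy)phenyl]prop-2-yn-1-ol (racemic) | COc1ccc(C(O)C#Cc2ccc(O[Si](C)(C)C(C)(C)C)cc2)c(OCc2ccccc2)c1 | intermediate
13 | (Z)-1-[2-(benzyloxy)-4-methoxyphenyl]-3-[4-(TBS-oxy)phenyl]-2-(tributylstannyl)prop-2-en-1-ol (racemic carbinol) | COc1ccc(C(O)/C(=C/c2ccc(O[Si](C)(C)C(C)(C)C)cc2)[Sn](CCCC)(CCCC)CCCC)c(OCc2ccccc2)c1 | intermediate
14 | (2E,3E)-4-[2-(benzyloxy)-4-methoxyphenyl]-1-[2,4-bis(TBS-oxy)phenyl]-4-hydroxy-2,3-bis[4-(TBS-oxy)benzylidene]butan-1-one (racemic carbinol) | COc1ccc(C(O)/C(=C/c2ccc(O[Si](C)(C)C(C)(C)C)cc2)/C(=C\c2ccc(O[Si](C)(C)C(C)(C)C)cc2)C(=O)c2ccc(O[Si](C)(C)C(C)(C)C)cc2O[Si](C)(C)C(C)(C)C)c(OCc2ccccc2)c1 | intermediate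
15 | (2E,3E)-1-[2-(benzyloxy)-4-methoxyphenyl]-4-[2,4-bis(TBS-oxy)phenyl]-2,3-bis[4-(TBS-oxy)benzylidene]butane-1,4-dione | COc1ccc(C(=O)/C(=C/c2ccc(O[Si](C)(C)C(C)(C)C)cc2)/C(=C\c2ccc(O[Si](C)(C)C(C)(C)C)cc2)C(=O)c2ccc(O[Si](C)(C)C(C)(C)C)cc2O[Si](C)(C)C(C)(C)C)c(OCc2ccccc2)c1 | intermediate
16 | (2E,3E)-1-[2-(benzyloxy)-4-methoxyphenyl]-4-(2,4-dihydroxyphenyl)-2,3-bis(4-hydroxybenzylidene)butane-1,4-dione (key-step precursor) | COc1ccc(C(=O)/C(=C/c2ccc(O)cc2)/C(=C\c2ccc(O)cc2)C(=O)c2ccc(O)cc2O)c(OCc2ccccc2)c1 | intermediate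
17 | 7-hydroxy-2-(4-hydroxyphenyl)chroman-4-one carrying at C3 the (E)-1-[2-(benzyloxy)-4-methoxyphenyl]-3-(4-hydroxyphenyl)-1-oxoprop-2-en-2-yl group (C2 and C3 not fixed, erased later) | COc1ccc(C(=O)/C(=C/c2ccc(O)cc2)C2C(c3ccc(O)cc3)Oc3cc(O)ccc3C2=O)c(OCc2ccccc2)c1 | intermediate
18 | spirodienone enol: cyclopentane fused to C2–C3 of the 7-hydroxychroman-4-one, its other three atoms being the spiro carbon of a cyclohexa-2,5-dien-4-one (on C2), a CH bearing 4-hydroxyphenyl, and a carbon (on C3) with an exocyclic C=C(OH)[2-(benzyloxy)-4-methoxyphenyl] enol | COc1ccc(C(O)=C2C(c3ccc(O)cc3)C3(C=CC(=O)C=C3)C3Oc4cc(O)ccc4C(=O)C23)c(OCc2ccccc2)c1 | intermediate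
19 | chromone enol: 3-{1-[2-(benzyloxy)-4-methoxyphenyl]-1-hydroxy-3,3-bis(4-hydroxyphenyl)prop-1-en-2-yl}-7-hydroxy-4H-chromen-4-one | COc1ccc(C(O)=C(c2coc3cc(O)ccc3c2=O)C(c2ccc(O)cc2)c2ccc(O)cc2)c(OCc2ccccc2)c1 | intermediate
20 | (2R)-3-{1-[2-(benzyloxy)-4-methoxyphenyl]-3,3-bis(4-hydroxyphenyl)-1-oxopropan-2-yl}-7-hydroxy-4H-chromen-4-one (key-step product) | COc1ccc(C(=O)[C@@H](c2coc3cc(O)ccc3c2=O)C(c2ccc(O)cc2)c2ccc(O)cc2)c(OCc2ccccc2)c1 | intermediate
21 | (2R)-7-hydroxy-3-[1-(2-hydroxy-4-methoxyphenyl)-3,3-bis(4-hydroxyphenyl)-1-oxopropan-2-yl]-4H-chromen-4-one | COc1ccc(C(=O)[C@@H](c2coc3cc(O)ccc3c2=O)C(c2ccc(O)cc2)c2ccc(O)cc2)c(O)c1 | target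

**Step count**
- Total step count: 13.
- Longest linear sequence: 9 steps (steps 4, 5, 7, 8, 9, 10, 11, 12, 13).

**Steps most likely to fail**

1. **Step 12.**
   - Risk: the sequence may stop at the flavanone stage. The ipso attack may revert faster than the spiro ring fragments. The quinone methide may be captured intermolecularly. The enol may be protonated without facial bias, or the product may enolise again under the acid.
   - Fallback: known chemistry only, with no aryl shift. It sets out from 12 and 1 and comes back at 20.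
   - From 12: Red-Al trans-reduction gives the (E)-allylic alcohol F1, and MnO2 gives the chalcone F2.
   - Hayashi–Miyaura addition of 4-(TBS-oxy)phenylboronic acid with [Rh(cod)OH]2 then gives the β,β-diaryl ketone F3.
   - From 1: silylation gives the bis-TBS acetophenone F4. Side-chain bromination with phenyltrimethylammonium tribromide gives the phenacyl bromide F5.
   - Alkylation of the lithium enolate of F3 (LiHMDS) with F5 gives the racemic 1,4-diketone F6, and Bu4NF/AcOH gives the tetraphenol F7.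
   - The one-carbon annulation used for isoflavones (BF3·OEt2, DMF, MsCl) acts on the only CH2 next to an ortho-hydroxyaryl ketone and gives the racemic chromone F8.
   - Preparative HPLC on a chiral stationary phase separates F8 and delivers 20.

2. **Step 9.**
   - Risk: slow transmetalation at two fully substituted alkenyl carbons leaves time for protodestannylation and homocoupling.
   - Fallback: it sets out from 8, 6 and 10 and comes back at 14. The Cα–Cα' bond is made at an sp carbon and the carbinol C–C bond is made last.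
   - Compound 8 with n-BuLi and then water gives the terminal alkyne F9.
   - Sonogashira coupling of F9 with 6 (PdCl2(PPh3)2, CuI, Et3N) gives the enynone F10.
   - Pd(PPh3)4-catalysed syn-hydrostannation delivers hydride to the alkyne carbon next to the donor aryl ring and tin to the carbon next to the acylvinyl group. This gives the dienylstannane F11.
   - I2 converts F11 into the dienyl iodide F12.
   - Nozaki–Hiyama–Kishi addition of F12 to aldehyde 10 (CrCl2, catalytic NiCl2, DMF) spares the ketone and gives 14.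

3. **Step 8.**
   - Risk: conjugation of the alkyne with the donor aryl ring may compete with the hydroxyl direction. This would erode regiocontrol and allow some syn addition.
   - Fallback: it sets out from 12 and comes back at 20.
   - MnO2 oxidises 12 to the ynone F13.
   - Polarity-controlled Pd(PPh3)4-catalysed syn-hydrostannation places tin α to the carbonyl and gives the α-stannyl enone F14.
   - Coupling of F14 with 6 under the conditions of step 9 gives the (2Z,3E) isomer F15 of 15.
   - Desilylation as in step 11 gives the (2Z,3E) isomer F16 of 16.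
   - F16 is submitted to step 12 as such, because the alkene geometry of the acceptor arm is lost at the quinone methide stage.

**Further compounds**
F1 | step 12 | (E)-1-[2-(benzyloxy)-4-methoxyphenyl]-3-[4-(TBS-oxy)phenyl]prop-2-en-1-ol (racemic) | COc1ccc(C(O)/C=C/c2ccc(O[Si](C)(C)C(C)(C)C)cc2)c(OCc2ccccc2)c1
F2 | step 12 | (E)-1-[2-(benzyloxy)-4-methoxyphenyl]-3-[4-(TBS-oxy)phenyl]prop-2-en-1-one | COc1ccc(C(=O)/C=C/c2ccc(O[Si](C)(C)C(C)(C)C)cc2)c(OCc2ccccc2)c1
F3 | step 12 | 1-[2-(benzyloxy)-4-methoxyphenyl]-3,3-bis[4-(TBS-oxy)phenyl]propan-1-one | COc1ccc(C(=O)CC(c2ccc(O[Si](C)(C)C(C)(C)C)cc2)c2ccc(O[Si](C)(C)C(C)(C)C)cc2)c(OCc2ccccc2)c1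
F4 | step 12 | 1-[2,4-bis(TBS-oxy)phenyl]ethanone | CC(=O)c1ccc(O[Si](C)(C)C(C)(C)C)cc1O[Si](C)(C)C(C)(C)C
F5 | step 12 | 2-bromo-1-[2,4-bis(TBS-oxy)phenyl]ethanone | O=C(CBr)c1ccc(O[Si](C)(C)C(C)(C)C)cc1O[Si](C)(C)C(C)(C)C
F6 | step 12 | racemic 1-[2-(benzyloxy)-4-methoxyphenyl]-2-{bis[4-(TBS-oxy)phenyl]methyl}-4-[2,4-bis(TBS-oxy)phenyl]butane-1,4-dione | COc1ccc(C(=O)C(CC(=O)c2ccc(O[Si](C)(C)C(C)(C)C)cc2O[Si](C)(C)C(C)(C)C)C(c2ccc(O[Si](C)(C)C(C)(C)C)cc2)c2ccc(O[Si](C)(C)C(C)(C)C)cc2)c(OCc2ccccc2)c1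
F7 | step 12 | racemic 1-[2-(benzyloxy)-4-methoxyphenyl]-2-[bis(4-hydroxyphenyl)methyl]-4-(2,4-dihydroxyphenyl)butane-1,4-dione | COc1ccc(C(=O)C(CC(=O)c2ccc(O)cc2O)C(c2ccc(O)cc2)c2ccc(O)cc2)c(OCc2ccccc2)c1
F8 | step 12 | racemic form of 20 | COc1ccc(C(=O)C(c2coc3cc(O)ccc3c2=O)C(c2ccc(O)cc2)c2ccc(O)cc2)c(OCc2ccccc2)c1
F9 | step 9 | tert-butyl(4-ethynylphenoxy)dimethylsilane | C#Cc1ccc(O[Si](C)(C)C(C)(C)C)cc1
F10 | step 9 | (E)-1-[2,4-bis(TBS-oxy)phenyl]-2-[4-(TBS-oxy)benzylidene]-4-[4-(TBS-oxy)phenyl]but-3-yn-1-one | CC(C)(C)[Si](C)(C)Oc1ccc(C#C/C(=C\c2ccc(O[Si](C)(C)C(C)(C)C)cc2)C(=O)c2ccc(O[Si](C)(C)C(C)(C)C)cc2O[Si](C)(C)C(C)(C)C)cc1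
F11 | step 9 | 1-[2,4-bis(TBS-oxy)phenyl]-2-[4-(TBS-oxy)benzylidene]-4-[4-(TBS-oxy)phenyl]-3-(tributylstannyl)but-3-en-1-one, tin trans to its neighbouring aryl group, benzylidene aryl trans to the ketone | CCCC[Sn](CCCC)(CCCC)/C(=C/c1ccc(O[Si](C)(C)C(C)(C)C)cc1)/C(=C\c1ccc(O[Si](C)(C)C(C)(C)C)cc1)C(=O)c1ccc(O[Si](C)(C)C(C)(C)C)cc1O[Si](C)(C)C(C)(C)C
F12 | step 9 | the corresponding 3-iodo diene, iodine trans to its neighbouring aryl group | I/C(=C/c1ccc(O[Si](C)(C)C(C)(C)C)cc1)/C(=C\c1ccc(O[Si](C)(C)C(C)(C)C)cc1)C(=O)c1ccc(O[Si](C)(C)C(C)(C)C)cc1O[Si](C)(C)C(C)(C)C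
F13 | step 8 | 1-[2-(benzyloxy)-4-methoxyphenyl]-3-[4-(TBS-oxy)phenyl]prop-2-yn-1-one | COc1ccc(C(=O)C#Cc2ccc(O[Si](C)(C)C(C)(C)C)cc2)c(OCc2ccccc2)c1
F14 | step 8 | (E)-1-[2-(benzyloxy)-4-methoxyphenyl]-3-[4-(TBS-oxy)phenyl]-2-(tributylstannyl)prop-2-en-1-one | COc1ccc(C(=O)/C(=C\c2ccc(O[Si](C)(C)C(C)(C)C)cc2)[Sn](CCCC)(CCCC)CCCC)c(OCc2ccccc2)c1
F15 | step 8 | (2Z,3E) isomer of 15 | COc1ccc(C(=O)/C(=C\c2ccc(O[Si](C)(C)C(C)(C)C)cc2)/C(=C\c2ccc(O[Si](C)(C)C(C)(C)C)cc2)C(=O)c2ccc(O[Si](C)(C)C(C)(C)C)cc2O[Si](C)(C)C(C)(C)C)c(OCc2ccccc2)c1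
F16 | step 8 | (2Z,3E) isomer of 16 | COc1ccc(C(=O)/C(=C\c2ccc(O)cc2)/C(=C\c2ccc(O)cc2)C(=O)c2ccc(O)cc2O)c(OCc2ccccc2)c1
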